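## Structural features

The target is a flavone: benzo ring A is fused to the 4-pyranone ring C along C4a–C8a, and the catechol ring B is attached through C2–C1'. There is no stereocentre, so every difficulty is positional. Ring A carries three adjacent oxygens at C5, C6 and C7 and a single C–H at C8. O6 and O7 are sulfate monoesters, O5 is a free hydroxyl hydrogen-bonded to the C4 carbonyl, and both ring B hydroxyls are free. The fragile parts are the aryl O–SO3 bonds (cleaved by aqueous acid, inert to base; the acid form is less stable than its salts), the electron-rich polyphenol rings (oxidised in alkali under air) and the O1–C2 enol-ether bond of ring C (opened by hot strong acid or hot strong alkali). The real problems are two: an oxygen at C6 of a 5,7-dioxygenated flavone cannot be installed selectively by oxidation, and five phenolic oxygens must be told apart so that only O6 and O7 are sulfated. The key step exploits the fact that C4a has two ortho oxygens, O5 and O1. Because O1–C2 can be hydrolysed to a 1,3-diketone and re-formed from either oxygen, a 5,7,8-pattern is the ring C isomer of the 5,6,7-pattern. C8, para to O5, is the carbon that phenoxide-directed oxidation does reach. The chelated 5-hydroxyl is also the one hydroxyl that amine–SO3 reagents leave alone, which settles the sulfation of ring A once ring B is masked.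

## Logic of the disconnections

18 to 16 (through 17). The two S–O bonds of ring B sulfonyl groups are put back and the counter-ion is changed. A free ring B catechol would compete in the sulfation, and a methanesulfonate is the one mask that survives the hot acid of the key step and still leaves by S–O fission in base, where aryl sulfate anions are inert. The demand is that hydroxide attacks sulfonyl sulfur faster than C2 of ring C, and that the acid form is generated last and cold.

16 to 14 and 15. The O6–S and O7–S bonds are cut. Sulfate monoesters are the most fragile groups, so they go on second to last, and 14 is a neutral triol that can be purified normally. The demand is that O5 stays free (chelation to C4=O) and that two adjacent hydroxyls are both sulfated, which needs excess 15.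

14 to 11 (key). The O1–C2 bond of 14 is broken and ring C is re-formed through the other ortho oxygen, which returns the 5,7,8-pattern; a methyl group is put on O7. This moves the oxidation problem from C6, which cannot be addressed, to C8, which can. The demand is reversible ring opening in an acid hot enough to cleave the methyl ether, an equilibrium on the side of 14, and a ring B mask indifferent to that acid. The structures of 11 and 14 are consistent with this transposition (former O8 becomes O6, former O1 becomes the 5-hydroxyl), so neither needed correction. The design of 11 is kept, because a sulfonate is the only ring B mask that is stable to the acid and removable with the sulfates in place. What is tightened is the route around it: little base and low temperature in step 5, and a sulfating agent in step 7 that leaves no by-product.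

11 to 8 and 9. The C8–O bond is cut. C8 is para to the 5-phenoxide, the position that 9 attacks. The gain is the natural 5,7-pattern. The demand is that O7 is capped, so that the 7-phenoxide does not dominate, and that ring B survives alkali for the duration of the oxidation.

8 to 6 and 7. The two ring B O–S bonds are cut. The sulfonylation must precede step 5, because afterwards O8 would compete. The demand is that the chelated 5-hydroxyl is left alone, which controlled stoichiometry of 7 should secure.

6 to 5. The ketal is put back on ring B. It is only a temporary mask that allows O7 to be alkylated alone. The demand is that it leaves in aqueous acid without touching the methyl ether.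

5 to 3 and 4. The O7–CH3 bond is cut. In 3 only O7 and the chelated O5 are free, so one equivalent of 4 can only go to O7.

3 to 1 and 2. The two ketal C–O bonds are cut. In 1 the 7- and 4'-hydroxyls are of similar acidity, so direct methylation would not be selective, whereas 2 reacts only with the vicinal diol of ring B. This ends at 1, which already holds all fifteen skeletal carbons.

## Other disconnections considered

Alternative 1: The cut runs through C8–C8a and C4a–C5, removing ring A from a unit of rings B and C.
- Forward step: bromopyranone A1 and the tetraoxygenated diene A2 would combine by [4+2] addition (or its stepwise Mukaiyama–Michael/aldol equivalent) across C5=C6 of A1. Loss of HBr and methanol would aromatise the adduct to the 6-O-silyl flavone A3.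
- In favour: the oxygen pattern is written into A2, so the place of O6 does not depend on an equilibrium. The benzyl ethers of ring B allow a neutral hydrogenolysis after sulfation, which is better than the alkaline demesylation of step 8.
- Against: C5=C6 of a 4-pyranone is a vinylogous ester bond and a weak dienophile. A2 is a moisture-sensitive ketene acetal, and A1 needs its own synthesis, in which bromination at C3 competes. The silyl group on O6 must be removed again because O6 is to be sulfated, so differentiating O6 gains nothing for this target.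
- Comparison: on structure the two plans are equal, since both arrive at a 5,6,7-triol with masked ring B and both rely on the chelated 5-hydroxyl during sulfation. On mechanism the alternative uses kinetic regiocontrol by polarisation and avoids hot acid, whereas the chosen plan uses two classical reactions of an intact flavone. On step economy the alternative is convergent but longer, because A1 and A2 each need several steps before cycloaddition, desilylation, sulfation and hydrogenolysis.

Alternative 2: The cut is C4a–C8a, unfolding ring A into a polyketide chain masked as the pyrone A4.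
- Forward step: Mg(OMe)2 would open the lactone to the magnesium-chelated triketo ester, whose C4a carbanion adds to the ester carbonyl (Claisen condensation) to give the acylphloroglucinol chalcone A5.
- In favour: the step is mild and biomimetic, forms ring A with all its oxygens, and tolerates benzyl and 4-methoxybenzyl ethers. The alternative is better in protecting-group latitude and as a general entry to analogues with other B rings.
- Against: A5 is a chalcone, so ring C must still be closed and oxidised. Its two ortho hydroxyls are not equivalent, so closure can give the 6-O or the 8-O ether. The positional question that the chosen key step settles by equilibrium therefore returns under kinetic control. Aldol folding competes with Claisen folding, the enone of A4 can add methoxide, and A4 needs a multistep assembly.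
- Comparison: the alternative forms a C–C bond of the skeleton, whereas the chosen plan forms a C–O bond on a purchased skeleton. It is clearly longer in steps.

Alternative 3: The cuts are C7–C8 and C5–C6.
- Forward step: the dienolate from the 2-methyl group of pyranone ester A6 (LiN(iPr)2) would be acylated by the alkoxyacetate A7. A second enolisation at the alkoxy-bearing carbon and Dieckmann closure on the ring ester would give A8.
- In favour: the regiochemistry of ring A is fixed by construction, which is better than the chosen plan because nothing depends on the position of an equilibrium. Two C–C bonds form in one operation, the methoxymethyl group leaves in mild acid, and the final deprotection is again neutral hydrogenolysis.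
- Against: A6 needs several steps. Strong base can add to C6 of the pyranone. After the Claisen step the more acidic site is the methylene between ring and ketone, so the Dieckmann closure must proceed from a dianion.
- Comparison: in step count this alternative is about equal to the chosen plan. The chosen plan has the advantage of a commercial flavone and long-established reaction types. The alternative has the advantage of regiochemical certainty.

Key step: step 6

Assumption: the target is taken in the acid form drawn. It is made as the dipotassium salt 17 and set free by cold cation exchange as the last operation, because aryl hydrogen sulfates hydrolyse on storage and the salt is the form to keep.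

## Steps

Step 1
Reactants: 1 luteolin; 2 dichlorodiphenylmethane
Product: 3 2-(2,2-diphenyl-1,3-benzodioxol-5-yl)-5,7-dihydroxy-4H-chromen-4-one
Conditions: Ph2CCl2 (1.5 equiv), Ph2O, 175 °C, 30 min, N2
Reagents that add atoms: dichlorodiphenylmethane, ClC(Cl)(c1ccccc1)c1ccccc1
Why: Thermal ketalisation of a catechol with a gem-dichloride; only the vicinal 3',4'-diol can close the five-membered benzodioxole, so the 5- and 7-hydroxyls should stay free.

Step 2
Reactants: 3; 4 iodomethane
Product: 5 2-(2,2-diphenyl-1,3-benzodioxol-5-yl)-5-hydroxy-7-methoxy-4H-chromen-4-one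
Conditions: MeI (1.2 equiv), K2CO3 (1.5 equiv), DMF, rt, 12 h
Reagents that add atoms: iodomethane, CI
Why: Williamson O-methylation; the 7-hydroxyl is the acidic, unhindered phenol, while the 5-hydroxyl is held in a hydrogen bond to C4=O and should not react with one equivalent.

Step 3
Reactants: 5
Product: 6 2-(3,4-dihydroxyphenyl)-5-hydroxy-7-methoxy-4H-chromen-4-one
Conditions: AcOH–H2O (4:1), reflux, 3 h
Reagents that add atoms: none
Why: Acid hydrolysis of the diaryl ketal through the stabilised diphenyl oxocarbenium ion; the aryl methyl ether and the flavone are inert to aqueous acetic acid.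

Step 4
Reactants: 6; 7 methanesulfonyl chloride
Product: 8 4-(5-hydroxy-7-methoxy-4-oxo-4H-chromen-2-yl)-1,2-phenylene dimethanesulfonate
Conditions: MsCl (2.2 equiv), pyridine, 0 °C to rt
Reagents that add atoms: methanesulfonyl chloride, CS(=O)(=O)Cl
Why: O-sulfonylation of phenols; the two ring B hydroxyls are free and unhindered, whereas the chelated 5-hydroxyl reacts much more slowly, so 2.2 equivalents in the cold should stop at the bis-mesylate.

Step 5
Reactants: 8; 9 potassium peroxodisulfate
Product: 11 4-(5,8-dihydroxy-7-methoxy-4-oxo-4H-chromen-2-yl)-1,2-phenylene dimethanesulfonate, via potassium flavon-8-yl sulfate 10 (not isolated)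
Conditions: K2S2O8 (1.5 equiv), KOH (3 equiv), pyridine–H2O (1:1), 0–10 °C, 16 h, Ar; to pH 5, EtOAc wash (recovers 8); then HCl aq, Na2SO3, 80 °C, 30 min
Reagents that add atoms: potassium peroxodisulfate, [K+].[K+].[O-]S(=O)(=O)OOS(=O)(=O)[O-]
Why: Elbs persulfate oxidation: the 5-phenoxide attacks a peroxide oxygen of the reagent through its para carbon C8 to give aryl sulfate 10, which hot dilute acid hydrolyses with S–O fission. O7 is capped, so no second phenoxide competes; base is limited to three equivalents at or below 10 °C so that the ring B mesylates see little hydroxide, and unreacted 8 is recycled.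

Step 6
Reactants: 11
Product: 14 4-(5,6,7-trihydroxy-4-oxo-4H-chromen-2-yl)-1,2-phenylene dimethanesulfonate, via 5,7,8-trihydroxyflavone bis-mesylate 12 (not isolated), via ring-opened 1,3-diketone 13 (not isolated)
Conditions: 48% aq HBr–AcOH (1:2), reflux (ca. 120 °C), Ar, 8–12 h; poured into ice-water containing NaHSO3
Reagents that add atoms: none
Why: Wessely–Moser rearrangement run together with the ether cleavage. Bromide attacks the methyl group of the protonated 7-methoxy group (SN2) and frees triol 12. Protonation of the C4 carbonyl makes C2 an oxocarbenium-like centre; water adds there and the hemiketal opens by fission of O1–C2 to the 1,3-diketone 13, whose acyl-bearing carbon C4a now has two free ortho hydroxyls, the former O1 and the former O5. After rotation about C4–C4a the former 5-hydroxyl adds to the protonated C2 carbonyl in a 6-exo-trig closure and loss of water re-forms the pyranone, which creates the new O1–C2 bond and ring C of 14; the former O8 thereby becomes O6 and the former ring oxygen becomes the chelated 5-hydroxyl. No stereocentre is formed. The selectivity needed is positional and is thermodynamic: opening and closure are reversible in the hot acid, reclosure through the old oxygen only regenerates 12, and the equilibrium of this rearrangement lies on the side of the 5,6,7-isomer, so long heating should drain 12 into 14. Chemoselectivity rests on the acid stability of aryl sulfonate S–O bonds, which keeps ring B masked, and on the exclusion of air, since 11, 12 and 14 are oxidisable polyphenols.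

Step 7
Reactants: 14; 15 sulfur trioxide–triethylamine complex
Product: 16 bis(triethylammonium) 2-[3,4-bis(methylsulfonyloxy)phenyl]-5-hydroxy-4-oxo-4H-chromene-6,7-diyl bis(sulfate)
Conditions: Et3N·SO3 (6 equiv), Et3N (2 equiv), DMF, 60 °C, Ar, 16 h; silica, CH2Cl2–MeOH–Et3N
Reagents that add atoms: sulfur trioxide–triethylamine complex, CC[N+](CC)(CC)S(=O)(=O)[O-]
Why: O-sulfation of phenols by an amine–SO3 complex; the acidic 7-hydroxyl and then the 6-hydroxyl should react, while the 5-hydroxyl, hydrogen-bonded to C4=O and flanked by the new 6-sulfate, should stay free. The mesylates are inert to the weakly basic anhydrous medium.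

Step 8
Reactants: 16
Product: 18 2-(3,4-dihydroxyphenyl)-5-hydroxy-4-oxo-4H-chromene-6,7-diyl bis(hydrogen sulfate) (6-hydroxyluteolin 6,7-disulfate), via dipotassium disulfate salt 17 (not isolated)
Conditions: KOH aq (1 M, 8 equiv), degassed, 50 °C, Ar, 2 h; to pH 7, C18 desalting; sulfonic acid resin (H+ form), H2O, 0–5 °C; freeze-drying
Reagents that add atoms: none
Why: Alkaline cleavage of aryl methanesulfonates by attack of hydroxide at sulfur (S–O fission), conditions under which aryl sulfate anions are inert and the polyphenoxide form shields C2 of ring C from hydroxide. Desalting removes the methanesulfonate before cold cation exchange converts 17 into the acid form.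

## Compound list

1 | luteolin | O=c1cc(-c2ccc(O)c(O)c2)oc2cc(O)cc(O)c12 | starting material
2 | dichlorodiphenylmethane | ClC(Cl)(c1ccccc1)c1ccccc1 | starting material
3 | 2-(2,2-diphenyl-1,3-benzodioxol-5-yl)-5,7-dihydroxy-4H-chromen-4-one | O=c1cc(-c2ccc3c(c2)OC(c2ccccc2)(c2ccccc2)O3)oc2cc(O)cc(O)c12 | intermediate
4 | iodomethane | CI | starting material
5 | 2-(2,2-diphenyl-1,3-benzodioxol-5-yl)-5-hydroxy-7-methoxy-4H-chromen-4-one | COc1cc(O)c2c(=O)cc(-c3ccc4c(c3)OC(c3ccccc3)(c3ccccc3)O4)oc2c1 | intermediate
6 | 2-(3,4-dihydroxyphenyl)-5-hydroxy-7-methoxy-4H-chromen-4-one (7-O-methylluteolin) | COc1cc(O)c2c(=O)cc(-c3ccc(O)c(O)c3)oc2c1 | intermediate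
7 | methanesulfonyl chloride | CS(=O)(=O)Cl | starting material
8 | 4-(5-hydroxy-7-methoxy-4-oxo-4H-chromen-2-yl)-1,2-phenylene dimethanesulfonate | COc1cc(O)c2c(=O)cc(-c3ccc(OS(C)(=O)=O)c(OS(C)(=O)=O)c3)oc2c1 | intermediate
9 | potassium peroxodisulfate | [K+].[K+].[O-]S(=O)(=O)OOS(=O)(=O)[O-] | starting material
10 | potassium 2-[3,4-bis(methylsulfonyloxy)phenyl]-5-hydroxy-7-methoxy-4-oxo-4H-chromen-8-yl sulfate | COc1cc(O)c2c(=O)cc(-c3ccc(OS(C)(=O)=O)c(OS(C)(=O)=O)c3)oc2c1OS(=O)(=O)[O-].[K+] | intermediate
11 | 4-(5,8-dihydroxy-7-methoxy-4-oxo-4H-chromen-2-yl)-1,2-phenylene dimethanesulfonate | COc1cc(O)c2c(=O)cc(-c3ccc(OS(C)(=O)=O)c(OS(C)(=O)=O)c3)oc2c1O | intermediate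
12 | 4-(5,7,8-trihydroxy-4-oxo-4H-chromen-2-yl)-1,2-phenylene dimethanesulfonate | O=c1cc(-c2ccc(OS(C)(=O)=O)c(OS(C)(=O)=O)c2)oc2c(O)c(O)cc(O)c12 | intermediate
13 | 4-[3-oxo-3-(2,3,4,6-tetrahydroxyphenyl)propanoyl]-1,2-phenylene dimethanesulfonate | O=C(CC(=O)c1ccc(OS(C)(=O)=O)c(OS(C)(=O)=O)c1)c1c(O)cc(O)c(O)c1O | intermediate
14 | 4-(5,6,7-trihydroxy-4-oxo-4H-chromen-2-yl)-1,2-phenylene dimethanesulfonate | O=c1cc(-c2ccc(OS(C)(=O)=O)c(OS(C)(=O)=O)c2)oc2cc(O)c(O)c(O)c12 | intermediate
15 | sulfur trioxide–triethylamine complex | CC[N+](CC)(CC)S(=O)(=O)[O-] | starting material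
16 | bis(triethylammonium) 2-[3,4-bis(methylsulfonyloxy)phenyl]-5-hydroxy-4-oxo-4H-chromene-6,7-diyl bis(sulfate) | O=c1cc(-c2ccc(OS(C)(=O)=O)c(OS(C)(=O)=O)c2)oc2cc(OS(=O)(=O)[O-])c(OS(=O)(=O)[O-])c(O)c12.CC[NH+](CC)CC.CC[NH+](CC)CC | intermediate
17 | dipotassium 2-(3,4-dihydroxyphenyl)-5-hydroxy-4-oxo-4H-chromene-6,7-diyl bis(sulfate) | O=c1cc(-c2ccc(O)c(O)c2)oc2cc(OS(=O)(=O)[O-])c(OS(=O)(=O)[O-])c(O)c12.[K+].[K+] | intermediate
18 | 2-(3,4-dihydroxyphenyl)-5-hydroxy-4-oxo-4H-chromene-6,7-diyl bis(hydrogen sulfate) (6-hydroxyluteolin 6,7-disulfate) | O=c1cc(-c2ccc(O)c(O)c2)oc2cc(OS(=O)(=O)O)c(OS(=O)(=O)O)c(O)c12 | target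

## Step count and least certain steps

Total step count: 8. Longest linear sequence: 8 steps (1 to 18); the route is fully linear.

Step 6 (key step). The most likely failure is incomplete equilibration: demethylation may outrun ring opening, so that unrearranged 12 persists. Slow loss of a mesyl group over many hours at 120 °C and oxidation of the polyphenols by traces of air are the other risks. The fallback separates the two events and sets out from 11. BBr3 in CH2Cl2 (−78 °C to rt) would cleave the methyl ether without heat, and 12 would be isolated. Its isomerisation would then be run on its own in aqueous HCl–AcOH in a closed vessel at 110–120 °C, without bromide. Material that has not isomerised would be recovered by chromatography and resubjected. The fallback returns to the route at 14 and makes no compound outside the list.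

Step 5. The most likely failure is hydrolysis of a ring B mesylate by the alkali during the slow oxidation, after which the unmasked catechol is itself oxidised. Low conversion, as is usual for chelated phenoxides, is the second risk. The fallback changes the order so that no sulfonate meets alkali. It sets out from 5 and returns at 11.
- Elbs oxidation of 5 (K2S2O8, KOH, pyridine–H2O) would give potassium 2-(2,2-diphenyl-1,3-benzodioxol-5-yl)-5-hydroxy-7-methoxy-4-oxo-4H-chromen-8-yl sulfate F1.
- Solvolysis of F1 in wet THF with a trace of H2SO4 at or below 40 °C, mild enough to spare the ketal, would give 2-(2,2-diphenyl-1,3-benzodioxol-5-yl)-5,8-dihydroxy-7-methoxy-4H-chromen-4-one F2.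
- BnBr and K2CO3 in acetone would alkylate the unchelated O8 to give 8-(benzyloxy)-2-(2,2-diphenyl-1,3-benzodioxol-5-yl)-5-hydroxy-7-methoxy-4H-chromen-4-one F3.
- AcOH–H2O at reflux would remove the ketal to give 8-(benzyloxy)-2-(3,4-dihydroxyphenyl)-5-hydroxy-7-methoxy-4H-chromen-4-one F4.
- MsCl in pyridine would give 4-[8-(benzyloxy)-5-hydroxy-7-methoxy-4-oxo-4H-chromen-2-yl]-1,2-phenylene dimethanesulfonate F5.
- Hydrogenolysis (H2, Pd/C, EtOAc–THF) would free O8 and give 11.

Step 7. The most likely failure is incomplete sulfation of the hindered 6-hydroxyl next to the first sulfate, or over-sulfation at O5 when the reagent is pushed, giving a mixture of very polar salts that is hard to separate. The fallback introduces the sulfates as neutral protected diesters. It sets out from 14 and returns at 17.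
- 2,2,2-Trichloroethyl chlorosulfate with Et3N and 4-(dimethylamino)pyridine in THF at 0 °C would give 4-[5-hydroxy-4-oxo-6,7-bis[(2,2,2-trichloroethoxy)sulfonyloxy]-4H-chromen-2-yl]-1,2-phenylene dimethanesulfonate F6, which can be purified on silica.
- Zn and HCO2NH4 in MeOH would remove the trichloroethyl groups and give diammonium 2-[3,4-bis(methylsulfonyloxy)phenyl]-5-hydroxy-4-oxo-4H-chromene-6,7-diyl bis(sulfate) F7.
- F7 would enter the hydroxide treatment of step 8 in place of 16 and give 17.

Step 8. The most likely failure is slow departure of the second mesyl group, because the leaving oxygen then sits next to a phenoxide. Forcing the reaction invites addition of hydroxide to C2 with opening of ring C, oxidation of the catecholate, and hydrolysis of a sulfate during the acid exchange. The fallback removes the mesyl groups before any sulfate is present and makes the last deprotection a neutral hydrogenolysis. It sets out from 14 and returns at 18.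
- Ph2CCl2 (2) in Ph2O at 175 °C would tie the 6,7-diol up as 4-(9-hydroxy-8-oxo-2,2-diphenyl-8H-[1,3]dioxolo[4,5-g]chromen-6-yl)-1,2-phenylene dimethanesulfonate F8.
- LiN(iPr)2 (5 equiv) in THF, −78 to 0 °C, would remove the mesyl groups by elimination to sulfene, a path open only to this neutral, THF-soluble compound, and give 6-(3,4-dihydroxyphenyl)-9-hydroxy-2,2-diphenyl-8H-[1,3]dioxolo[4,5-g]chromen-8-one F9.
- BnBr and K2CO3 in DMF would give 6-[3,4-bis(benzyloxy)phenyl]-9-hydroxy-2,2-diphenyl-8H-[1,3]dioxolo[4,5-g]chromen-8-one F10.
- AcOH–H2O at reflux would give 2-[3,4-bis(benzyloxy)phenyl]-5,6,7-trihydroxy-4H-chromen-4-one F11.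
- Sulfation with 15 as in step 7 would give bis(triethylammonium) 2-[3,4-bis(benzyloxy)phenyl]-5-hydroxy-4-oxo-4H-chromene-6,7-diyl bis(sulfate) F12.
- Hydrogenolysis (H2, Pd/C, MeOH–H2O) would give bis(triethylammonium) 2-(3,4-dihydroxyphenyl)-5-hydroxy-4-oxo-4H-chromene-6,7-diyl bis(sulfate) F13.
- Cold cation exchange of F13 would give 18.

## Further compounds

F0 | step 6 | none | none
F1 | step 5 | potassium 2-(2,2-diphenyl-1,3-benzodioxol-5-yl)-5-hydroxy-7-methoxy-4-oxo-4H-chromen-8-yl sulfate | COc1cc(O)c2c(=O)cc(-c3ccc4c(c3)OC(c3ccccc3)(c3ccccc3)O4)oc2c1OS(=O)(=O)[O-].[K+]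
F2 | step 5 | 2-(2,2-diphenyl-1,3-benzodioxol-5-yl)-5,8-dihydroxy-7-methoxy-4H-chromen-4-one | COc1cc(O)c2c(=O)cc(-c3ccc4c(c3)OC(c3ccccc3)(c3ccccc3)O4)oc2c1O
F3 | step 5 | 8-(benzyloxy)-2-(2,2-diphenyl-1,3-benzodioxol-5-yl)-5-hydroxy-7-methoxy-4H-chromen-4-one | COc1cc(O)c2c(=O)cc(-c3ccc4c(c3)OC(c3ccccc3)(c3ccccc3)O4)oc2c1OCc1ccccc1
F4 | step 5 | 8-(benzyloxy)-2-(3,4-dihydroxyphenyl)-5-hydroxy-7-methoxy-4H-chromen-4-one | COc1cc(O)c2c(=O)cc(-c3ccc(O)c(O)c3)oc2c1OCc1ccccc1
F5 | step 5 | 4-[8-(benzyloxy)-5-hydroxy-7-methoxy-4-oxo-4H-chromen-2-yl]-1,2-phenylene dimethanesulfonate | COc1cc(O)c2c(=O)cc(-c3ccc(OS(C)(=O)=O)c(OS(C)(=O)=O)c3)oc2c1OCc1ccccc1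
F6 | step 7 | 4-[5-hydroxy-4-oxo-6,7-bis[(2,2,2-trichloroethoxy)sulfonyloxy]-4H-chromen-2-yl]-1,2-phenylene dimethanesulfonate | O=c1cc(-c2ccc(OS(C)(=O)=O)c(OS(C)(=O)=O)c2)oc2cc(OS(=O)(=O)OCC(Cl)(Cl)Cl)c(OS(=O)(=O)OCC(Cl)(Cl)Cl)c(O)c12
F7 | step 7 | diammonium 2-[3,4-bis(methylsulfonyloxy)phenyl]-5-hydroxy-4-oxo-4H-chromene-6,7-diyl bis(sulfate) | O=c1cc(-c2ccc(OS(C)(=O)=O)c(OS(C)(=O)=O)c2)oc2cc(OS(=O)(=O)[O-])c(OS(=O)(=O)[O-])c(O)c12.[NH4+].[NH4+]
F8 | step 8 | 4-(9-hydroxy-8-oxo-2,2-diphenyl-8H-[1,3]dioxolo[4,5-g]chromen-6-yl)-1,2-phenylene dimethanesulfonate | O=c1cc(-c2ccc(OS(C)(=O)=O)c(OS(C)(=O)=O)c2)oc2cc3OC(c4ccccc4)(c4ccccc4)Oc3c(O)c12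
F9 | step 8 | 6-(3,4-dihydroxyphenyl)-9-hydroxy-2,2-diphenyl-8H-[1,3]dioxolo[4,5-g]chromen-8-one | O=c1cc(-c2ccc(O)c(O)c2)oc2cc3OC(c4ccccc4)(c4ccccc4)Oc3c(O)c12
F10 | step 8 | 6-[3,4-bis(benzyloxy)phenyl]-9-hydroxy-2,2-diphenyl-8H-[1,3]dioxolo[4,5-g]chromen-8-one | O=c1cc(-c2ccc(OCc3ccccc3)c(OCc3ccccc3)c2)oc2cc3OC(c4ccccc4)(c4ccccc4)Oc3c(O)c12
F11 | step 8 | 2-[3,4-bis(benzyloxy)phenyl]-5,6,7-trihydroxy-4H-chromen-4-one | O=c1cc(-c2ccc(OCc3ccccc3)c(OCc3ccccc3)c2)oc2cc(O)c(O)c(O)c12
F12 | step 8 | bis(triethylammonium) 2-[3,4-bis(benzyloxy)phenyl]-5-hydroxy-4-oxo-4H-chromene-6,7-diyl bis(sulfate) | O=c1cc(-c2ccc(OCc3ccccc3)c(OCc3ccccc3)c2)oc2cc(OS(=O)(=O)[O-])c(OS(=O)(=O)[O-])c(O)c12.CC[NH+](CC)CC.CC[NH+](CC)CC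
F13 | step 8 | bis(triethylammonium) 2-(3,4-dihydroxyphenyl)-5-hydroxy-4-oxo-4H-chromene-6,7-diyl bis(sulfate) | O=c1cc(-c2ccc(O)c(O)c2)oc2cc(OS(=O)(=O)[O-])c(OS(=O)(=O)[O-])c(O)c12.CC[NH+](CC)CC.CC[NH+](CC)CC
A1 | alternative 1 | 2-[3,4-bis(benzyloxy)phenyl]-5-bromo-4H-pyran-4-one | O=c1cc(-c2ccc(OCc3ccccc3)c(OCc3ccccc3)c2)occ1Br
A2 | alternative 1 | 2-(tert-butyldimethylsilyloxy)-1-methoxy-1,3-bis(trimethylsilyloxy)buta-1,3-diene (either geometry at C1=C2) | C=C(O[Si](C)(C)C)C(O[Si](C)(C)C(C)(C)C)=C(OC)O[Si](C)(C)C
A3 | alternative 1 | 2-[3,4-bis(benzyloxy)phenyl]-6-(tert-butyldimethylsilyloxy)-5,7-dihydroxy-4H-chromen-4-one | O=c1cc(-c2ccc(OCc3ccccc3)c(OCc3ccccc3)c2)oc2cc(O)c(O[Si](C)(C)C(C)(C)C)c(O)c12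
A4 | alternative 2 | 6-[(E)-4-[3,4-bis(benzyloxy)phenyl]-2-oxobut-3-en-1-yl]-4-hydroxy-5-[(4-methoxybenzyl)oxy]-2H-pyran-2-one | O=C(/C=C/c1ccc(OCc2ccccc2)c(OCc2ccccc2)c1)Cc1oc(=O)cc(O)c1OCc1ccc(OC)cc1
A5 | alternative 2 | (E)-3-[3,4-bis(benzyloxy)phenyl]-1-[2,4,6-trihydroxy-3-[(4-methoxybenzyl)oxy]phenyl]prop-2-en-1-one | O=C(/C=C/c1ccc(OCc2ccccc2)c(OCc2ccccc2)c1)c1c(O)cc(O)c(OCc2ccc(OC)cc2)c1O
A6 | alternative 3 | methyl 6-[3,4-bis(benzyloxy)phenyl]-2-methyl-4-oxo-4H-pyran-3-carboxylate | COC(=O)c1c(C)oc(-c2ccc(OCc3ccccc3)c(OCc3ccccc3)c2)cc1=O
A7 | alternative 3 | methyl 2-(methoxymethoxy)acetate | COCOCC(=O)OC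
A8 | alternative 3 | 2-[3,4-bis(benzyloxy)phenyl]-5,7-dihydroxy-6-(methoxymethoxy)-4H-chromen-4-one | COCOc1c(O)cc2oc(-c3ccc(OCc4ccccc4)c(OCc4ccccc4)c3)cc(=O)c2c1O
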